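In the red run 92.3% of the Za and Zb charged is left at 15.0 min, and in the grey run 92.1%, although grey holds 2.25 times the substrate of red.

| flask | Za | Zb | Zc | Zd | remark | time |
|---|---|---|---|---|---|---|
| red | 0.20 M | 0.20 M | 0.24 M | 0.33 mM | run made earlier |  |
| grey | 0.45 M | 0.45 M | 0.24 M | 0.33 mM | run made earlier |  |
| teal | 0.30 M | 0.30 M | 0.36 M | 0.33 mM | run made earlier |  |
| flask | 0.30 M | 0.30 M | 0.240 M | 0.33 mM |  | 15 min |

| run | time / min | Zf / % | Zg / % |
|---|---|---|---|
| red | 1.33 | 0.7 | 1.2 |
| red | 4.00 | 2.3 | 1.8 |
| red | 8.00 | 2.8 | 2.0 |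
| red | 10.0 | 4.4 | 3.1 |
| red | 15.0 | 5.6 | 2.1 |
| grey | 1.33 | 1.8 | 0.9 |
| grey | 2.50 | 1.6 | 0.6 |
| grey | 4.00 | 2.1 | 0.9 |
| grey | 8.00 | 3.8 | 1.6 |
| grey | 15.0 | 5.7 | 2.2 |
| teal | 1.33 | 1.2 | 0.8 |
| teal | 4.00 | 3.4 | 1.4 |
| teal | 8.00 | 5.1 | 3.0 |
| teal | 10.0 | 5.5 | 3.4 |
| teal | 15.0 | 6.9 | 4.6 |

(standard deviation of a reading: 0.5 percentage points)

- excess of Zf over Zg in the product at 20 s
- excess of Zf over Zg in the product at 15 min
- part of the Za and Zb charged together that has reacted at 15 min

- Zd is single-handed; Za and Zb are mirror images of each other, charged as a racemate, each of them at the stated concentration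
- the numbers in the tables scatter with a standard deviation of 0.5 percentage points
- an excess is the difference of the two amounts in percent of their sum
- an excess is below zero if the other one leads

Zd is the catalyst and Zc the reagent; Zf comes from Za and Zg from Zb. The equal leftovers look at odds with the work of the catalyst. Let n be the turnovers, the moles of Zf and Zg made per mole of Zd charged (the turnover number). Red then gives 93.3 and grey 215, on equal Zd and Zc.

The two numbers agree once the substrate is read as a first-order drain with one time constant for both runs. The same fraction leaves in the same time, so at fixed Zc, Zd and time, n grows in step with the charge. The readings of red and grey together give about 236 /M, counted as turnovers per molar of Za and Zb charged.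

By my own reckoning, this flask has the Zc and Zd of those runs and 0.600 M of the two together. Its expected turnover count is therefore 142, which means 7.80% reacted at 15 min.

The forecast gives 8% reacted, with an excess of 29% at 15 min and 20% at 20 s, judging that “early selectivity may be lower”.

The simulated flask gives 8.29% reacted, with an excess of 30.2% at 15 min and 31.3% at 20 s. The last stands 11 percentage points above the forecast; the other two agree with it.

    Zc + Zd + Za → Zd + Zf (k = 162 /M²/min)
    Zc + Zd + Zb → Zd + Zg (k = 84.6 /M²/min)
    Zc + Zd → Zh (k = 0.204 /M/min)
    2 Zc → Ze (k = 0.0376 /M/min)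

The flask logged 151 turnovers, against 142 counted ahead. The time allowed is a part of why this flask stands at 8.29% reacted: the same flask run for tenfold the time, to 150 min, reaches 16.6%. That gain is 9.1% of what was missing, so the time is not the main reason.

A neighbour flask has 8.2 × 10⁻⁴ M of Zd, its other charges as here. There, 142 turnovers give 19.4% reacted; the computed neighbour reaches 17.1%, which is 125 turnovers.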